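The charges of our two flasks stand in the ratio 1.54, north's over north-east's. We call this the charge ratio: the factor between the two percentages of product for as long as the two solutions are alike.

| setting | Saturday's | Monday's | north-east | north |
|---|---|---|---|---|
| solid substrate | 1.8 M | 2.3 M | 1.3 M | 2.0 M |
| reagent | 2.6 M | 2.6 M | 2.60 M | 2.60 M |
| precatalyst | 2.6 mM | 2.6 mM | 2.6 mM | 2.6 mM |
| temperature | 95 °C | 106 °C |  |  |
| remark | run made earlier | run made earlier | at 110 °C until 3.0 h, from then on at 90 °C | at 110 °C throughout |
| time |  |  | 6.0 h | 6.0 h |

| run | time / h | product / % | solid substrate / % |
|---|---|---|---|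
| Saturday's | 1.00 | 0 | 77.3 |
| Saturday's | 2.00 | 0.8 | 65.8 |
| Saturday's | 3.00 | 0.1 | 58.8 |
| Saturday's | 6.00 | 2.3 | 49.1 |
| Saturday's | 12.0 | 7.3 | 42.5 |
| Monday's | 0.500 | 0 | 89.2 |
| Monday's | 0.833 | 0.1 | 86.6 |
| Monday's | 1.50 | 0.1 | 79.2 |
| Monday's | 3.00 | 1.2 | 65.1 |
| Monday's | 6.00 | 10.0 | 55.3 |

(readings scatter by 1 percentage point)

- as a solid, counted per litre of solution: solid substrate
- steps thought possible: reagent + free catalyst -> catalyst intermediate A; catalyst intermediate A -> by-product + catalyst intermediate B; starting material + catalyst intermediate B <-> catalyst intermediate C; catalyst intermediate C -> free catalyst + product; solid substrate <-> starting material; precatalyst -> free catalyst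
- at the start none of the solid substrate is in solution
- what has only dissolved of solid substrate counts as not reacted

- the flask that ends with the higher amount of product, in percent of the solid substrate charged, or "neither" when 2 percentage points or less lies between them (north-east / north / neither)
- final product, as a percentage of the solid substrate charged, in north-east
- final product, as a percentage of the solid substrate charged, in north

Saturday's run shows how solutions can come to be alike. Its solid curve flattens, and at 12.0 h the part that is neither solid nor product is 0.904 M, a reading with its scatter, which we carry over as the level of what dissolves. As a fraction of the charge that level is 0.695 in north-east and 0.452 in north, so we expect solid to lie on the bottom of both flasks up to 6.0 h.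

Saturday's first reading gives, with its scatter, a dissolving constant of 0.602 h⁻¹. The dissolved curve therefore starts with a slope of 0.418 h⁻¹ of the charge in north-east and 0.272 h⁻¹ in north, bends at about 1.66 h, and runs into its level.

We take it that a solution over solid does not feel how much solid lies beneath it. Equal heat then gives equal product per litre, and north-east's percentage stands above north's by the charge ratio: this is our zero of the scale. It lasts until 3.0 h, when north-east drops to 90 °C.

From 95 °C to 106 °C, six-hour product per litre rose by a factor of 5.56, a loose reading but larger than the charge ratio. So we expect north's curve to cross north-east's after the cooling, and north to end ahead.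

The forecast says north, with 8% (5% to 13%) for north-east and 20% (14% to 28%) for north. Multiplied by the charge ratio, its north marks 30.8% on our scale; for north-east, its grounds are that cooling “cuts turnover and activation about fourfold”.

The simulation gives 12.6% for north-east and 22.4% for north, so north ends ahead, and both values lie inside the forecast's ranges.

    reagent + free catalyst → catalyst intermediate A (k = 424 M⁻¹ h⁻¹, Ea = 59.0 kJ mol⁻¹)
    catalyst intermediate A → by-product + catalyst intermediate B (k = 603 h⁻¹, Ea = 94.0 kJ mol⁻¹)
    starting material + catalyst intermediate B ⇌ catalyst intermediate C (K = 9.61 M⁻¹, k = 3730 M⁻¹ h⁻¹, Ea = 61.0 kJ mol⁻¹, ΔH = 13.0 kJ mol⁻¹)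
    catalyst intermediate C → free catalyst + product (k = 466 h⁻¹, Ea = 107 kJ mol⁻¹)
    solid substrate ⇌ starting material, rate k5*(cs5 - [starting material]) while solid is left; crystals form when [starting material] > cs5 (solubility = 0.940 M, k = 0.509 h⁻¹)
    precatalyst → free catalyst (k = 0.0599 h⁻¹, Ea = 120 kJ mol⁻¹)
    (constants at 110 °C)

At 3.00 h, north-east's percentage of product over north's is 1.54, against the charge ratio of 1.54. Catalyst intermediate C stands at 6.42% of the catalyst in north-east and 6.42% in north. The difference in temperature programme is the main reason for the gap at the end: north, run on north-east's programme, ends at 8.18%, and north-east's 12.6% divided by the charge ratio gives 8.18%.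

The earlier runs and the new flask are calculated on assumed constants; scatter was added.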